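**Retrosynthetic overview**
1. The target is robinetinidol-(4β→6)-gallocatechin (upper unit 2R,3S,4R, rings A/B/C; lower unit (+)-gallocatechin, rings D/E/F). Last come hydrogenolysis of the benzyl ethers and a C8 bromine, the C3 hydroxyl from a C3 ketone (hydride anti to the C4 aryl), and that ketone from a C3 nitro group (Nef).
2. The interflavan bond C4 (ring C)–C6 (ring D) is made by Friedel–Crafts/Michael addition of C8-brominated hexa-O-benzyl-gallocatechin to a (2R)-3-nitro-2H-chromene, trans to the C2 aryl.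
3. Ring C is built by forming O1–C8a and C2–C3 in one pot from 3,4,5-tris(benzyloxy)benzaldehyde and an achiral 4-methoxy-4-(2-nitroethyl)cyclohexadienone: asymmetric Henry reaction, then oxa-Michael addition and loss of methanol, which also makes ring A aromatic.
4. Enabling feature: besides O1, ring A carries only the C7 hydroxyl, para to C4a and meta to C8a (no oxygen at C5), so ring A is the aromatized form of a para-quinol ether whose enone β-carbon is C8a. C3 is an oxygen-bearing carbon between C2 and C4, so it can be carried as C–NO2.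
5. Ring order: B (bought) → C together with aromatic A (step 3) → dehydrogenation of ring C → union with the preformed D/E/F unit.

Key step: step 3

Remark (assumption): trans-4-hydroxy-β-nitrostyrene, 3,4,5-tris(benzyloxy)benzaldehyde and (+)-gallocatechin are taken as commercial; which antipode of the bis(oxazoline) ligand gives the 2R carbinol in step 3 is to be fixed by a test run, and the route is written for that antipode.

Step 1
Reactants: 1 4-[(E)-2-nitroethenyl]phenol
Product: 2 4-(2-nitroethyl)phenol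
Conditions: NaBH4 (2.5 equiv), silica gel, CHCl3–i-PrOH, 0 °C to rt; aq. NH4Cl
Reagents that add atoms: none
Why: Conjugate hydride reduction of a nitroalkene by NaBH4 should give the nitronate, protonated on work-up, with silica gel suppressing Michael dimerization; no stereocenter is formed.

Step 2
Reactants: 2 4-(2-nitroethyl)phenol
Product: 3 4-methoxy-4-(2-nitroethyl)cyclohexa-2,5-dien-1-one
Conditions: PhI(OAc)2 (1.1 equiv), MeOH, 0 °C
Reagents that add atoms: methanol CO
Why: Hypervalent-iodine oxidative dearomatization of a para-alkylphenol in methanol should give the achiral quinol methyl ether, the nitroalkyl chain being inert.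

Step 3
Reactants: 3 4-methoxy-4-(2-nitroethyl)cyclohexa-2,5-dien-1-one (2 equiv); 4 3,4,5-tris(benzyloxy)benzaldehyde
Product: 7 (2R)-3-nitro-2-[3,4,5-tris(benzyloxy)phenyl]chroman-7-ol (C3 epimers), via nitroaldol adduct 5 (not isolated), via methoxy-hexahydrochromenone 6 (not isolated)
Conditions: Cu(OAc)2·H2O (10 mol %), 2,2'-(propane-2,2-diyl)bis[(3aR,8aS)-3a,8a-dihydro-8H-indeno[1,2-d]oxazole] (11 mol %), i-PrOH–THF, 0 °C; then volatiles removed, TsOH·H2O (20 mol %), CH2Cl2, rt
Reagents that add atoms: none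
Why: Proposed new method: the Cu(OAc)2–bis(oxazoline) complex forms the nitronate of 3 and adds it to one face of aldehyde 4 (Henry reaction, C2–C3, giving 5); under acid the new C2 hydroxyl adds 6-exo-trig to an enone β-carbon (oxa-Michael, O1–C8a, closing ring C, giving 6), and enolization with loss of methanol from C4a makes ring A aromatic with its hydroxyl at C7. The closest known reaction types are the copper-catalysed enantioselective Henry reaction of nitroalkanes with aromatic aldehydes and the acid-promoted Michael addition–aromatization of para-quinol ethers with oxygen nucleophiles; running them in one pot on a nitroalkyl quinol ether is the new part. C2 is set by the ligand (2R), C3 is not controlled and is erased in step 4, and the C4a and C8a centres of 6 vanish on aromatization. The step needs the hydroxyl to attack C8a only: the C2–C3–C4 tether places it six atoms from either enone β-carbon, the two β-carbons are equivalent so both give the same arene, and the weak acetate base followed by acidic closure should keep retro-Henry erosion of C2 small.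

Step 4
Reactants: 7 (2R)-3-nitro-2-[3,4,5-tris(benzyloxy)phenyl]chroman-7-ol
Product: 8 (2R)-3-nitro-2-[3,4,5-tris(benzyloxy)phenyl]-2H-chromen-7-ol
Conditions: DDQ (1.1 equiv), 1,4-dioxane, rt to 60 °C
Reagents that add atoms: none
Why: DDQ dehydrogenation of a para-alkylphenol (hydride loss from C4, para to the free C7 hydroxyl, then loss of the acidic C3 proton) should give the conjugated nitroalkene under neutral conditions that leave C2 untouched.

Step 5
Reactants: 9 (+)-gallocatechin
Product: 10 (2R,3S)-3,5,7-tris(benzyloxy)-2-[3,4,5-tris(benzyloxy)phenyl]chroman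
Conditions: NaH (6.6 equiv), BnBr (6.6 equiv), DMF, 0 °C to rt
Reagents that add atoms: benzyl bromide BrCc1ccccc1
Why: Williamson etherification of the five phenols and the C3 alcohol; no bond to a stereocenter is broken.

Step 6
Reactants: 10 (2R,3S)-3,5,7-tris(benzyloxy)-2-[3,4,5-tris(benzyloxy)phenyl]chroman
Product: 11 (2R,3S)-3,5,7-tris(benzyloxy)-8-bromo-2-[3,4,5-tris(benzyloxy)phenyl]chroman
Conditions: NBS (1.0 equiv), CH2Cl2, −78 to 0 °C
Reagents that add atoms: N-bromosuccinimide O=C1CCC(=O)N1Br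
Why: Electrophilic aromatic bromination should take place at C8, the most reactive position of ring D in O-benzylated flavan-3-ols, which leaves C6 as the only open nucleophilic site.

Step 7
Reactants: 8 (2R)-3-nitro-2-[3,4,5-tris(benzyloxy)phenyl]-2H-chromen-7-ol; 11 (2R,3S)-3,5,7-tris(benzyloxy)-8-bromo-2-[3,4,5-tris(benzyloxy)phenyl]chroman (1.5 equiv)
Product: 12 (2R,3S)-3,5,7-tris(benzyloxy)-8-bromo-6-{(2R,4R)-7-hydroxy-3-nitro-2-[3,4,5-tris(benzyloxy)phenyl]chroman-4-yl}-2-[3,4,5-tris(benzyloxy)phenyl]chroman (C3 epimers of the upper unit)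
Conditions: Zn(OTf)2 (20 mol %), (CF3)2CHOH–CH2Cl2, 0 °C to rt
Reagents that add atoms: none
Why: Friedel–Crafts alkylation of an electron-rich arene by a nitroalkene (Michael type, known for 3-nitro-2H-chromenes) should join C6 of ring D to C4, the arene attacking anti to the C2 aryl group, which sits pseudo-axial to avoid A(1,2) strain with the nitro group, so that C4 becomes R (2,4-trans).

Step 8
Reactants: 12 nitro adduct (C3 epimers)
Product: 13 (2R,4R)-4-{(2R,3S)-3,5,7-tris(benzyloxy)-8-bromo-2-[3,4,5-tris(benzyloxy)phenyl]chroman-6-yl}-7-hydroxy-2-[3,4,5-tris(benzyloxy)phenyl]chroman-3-one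
Conditions: KOt-Bu (2.2 equiv), THF, −78 °C, 10 min; then added to aq. TiCl3 (6 equiv)/NH4OAc buffer (pH 5–6), 0 °C to rt
Reagents that add atoms: water O
Why: Reductive Nef reaction: TiCl3 should reduce the nitronate to the imine, which the buffer hydrolyses to the C3 ketone; the short, cold nitronate stage and the near-neutral buffer are meant to protect the C2 and C4 centres.

Step 9
Reactants: 13 C3 ketone
Product: 14 (2R,3S,4R)-4-{(2R,3S)-3,5,7-tris(benzyloxy)-8-bromo-2-[3,4,5-tris(benzyloxy)phenyl]chroman-6-yl}-2-[3,4,5-tris(benzyloxy)phenyl]chroman-3,7-diol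
Conditions: NaBH4 (2 equiv), THF–MeOH, −40 to 0 °C
Reagents that add atoms: none
Why: Hydride reduction of a ketone; with the C2 aryl pseudo-equatorial and the bulky C4 aryl pseudo-axial, hydride should enter anti to the C4 aryl and give the 3S alcohol, cis to the C4 aryl and trans to the C2 aryl.

Step 10
Reactants: 14 protected dimer
Product: 15 robinetinidol-(4β→6)-gallocatechin (target)
Conditions: H2 (1 atm), Pd(OH)2/C, Et3N (2 equiv), THF–MeOH–H2O, rt
Reagents that add atoms: none
Why: Catalytic hydrogenolysis should cleave the nine benzyl ethers and the aryl C–Br bond in one operation, with Et3N taking up HBr; the interflavan bond of a C5-unsubstituted ring A is acid-stable and no stereocenter is touched.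

**Compound list**
1 | 4-[(E)-2-nitroethenyl]phenol | Oc1ccc(/C=C/[N+](=O)[O-])cc1 | starting material
2 | 4-(2-nitroethyl)phenol | Oc1ccc(CC[N+](=O)[O-])cc1 | intermediate
3 | 4-methoxy-4-(2-nitroethyl)cyclohexa-2,5-dien-1-one | O=C1C=CC(OC)(CC[N+](=O)[O-])C=C1 | intermediate
4 | 3,4,5-tris(benzyloxy)benzaldehyde | O=Cc1cc(OCc2ccccc2)c(OCc2ccccc2)c(OCc2ccccc2)c1 | starting material
5 | 4-{(3R)-3-hydroxy-2-nitro-3-[3,4,5-tris(benzyloxy)phenyl]propyl}-4-methoxycyclohexa-2,5-dien-1-one (C2 epimers of the chain) | O[C@H](c1cc(OCc2ccccc2)c(OCc2ccccc2)c(OCc2ccccc2)c1)C([N+](=O)[O-])CC1(OC)C=CC(=O)C=C1 | intermediate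
6 | (2R)-4a-methoxy-3-nitro-2-[3,4,5-tris(benzyloxy)phenyl]-3,4,4a,8a-tetrahydro-2H-chromen-7(8H)-one (cis-fused; C3, C4a, C8a not assigned) | O1[C@H](c3cc(OCc4ccccc4)c(OCc4ccccc4)c(OCc4ccccc4)c3)C([N+](=O)[O-])CC2(OC)C=CC(=O)CC12 | intermediate
7 | (2R)-3-nitro-2-[3,4,5-tris(benzyloxy)phenyl]chroman-7-ol (C3 epimers) | Oc1ccc2c(c1)O[C@H](c1cc(OCc3ccccc3)c(OCc3ccccc3)c(OCc3ccccc3)c1)C([N+](=O)[O-])C2 | intermediate
8 | (2R)-3-nitro-2-[3,4,5-tris(benzyloxy)phenyl]-2H-chromen-7-ol | Oc1ccc2c(c1)O[C@H](c1cc(OCc3ccccc3)c(OCc3ccccc3)c(OCc3ccccc3)c1)C([N+](=O)[O-])=C2 | intermediate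
9 | (+)-gallocatechin, (2R,3S) | Oc1cc2c(c(O)c1)C[C@H](O)[C@@H](c1cc(O)c(O)c(O)c1)O2 | starting material
10 | (2R,3S)-3,5,7-tris(benzyloxy)-2-[3,4,5-tris(benzyloxy)phenyl]chroman | c1ccccc1COc1cc2c(c(OCc3ccccc3)c1)C[C@H](OCc1ccccc1)[C@@H](c1cc(OCc3ccccc3)c(OCc3ccccc3)c(OCc3ccccc3)c1)O2 | intermediate
11 | (2R,3S)-3,5,7-tris(benzyloxy)-8-bromo-2-[3,4,5-tris(benzyloxy)phenyl]chroman | c1ccccc1COc1c(Br)c2c(c(OCc3ccccc3)c1)C[C@H](OCc1ccccc1)[C@@H](c1cc(OCc3ccccc3)c(OCc3ccccc3)c(OCc3ccccc3)c1)O2 | intermediate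
12 | nitro adduct, upper unit (2R,4R), C3 epimers; lower unit (2R,3S) | Oc1ccc2c(c1)O[C@H](c1cc(OCc3ccccc3)c(OCc3ccccc3)c(OCc3ccccc3)c1)C([N+](=O)[O-])[C@H]2c1c(OCc3ccccc3)c(Br)c2c(c1OCc3ccccc3)C[C@H](OCc1ccccc1)[C@@H](c1cc(OCc3ccccc3)c(OCc3ccccc3)c(OCc3ccccc3)c1)O2 | intermediate
13 | C3 ketone, upper unit (2R,4R) | Oc1ccc2c(c1)O[C@H](c1cc(OCc3ccccc3)c(OCc3ccccc3)c(OCc3ccccc3)c1)C(=O)[C@H]2c1c(OCc3ccccc3)c(Br)c2c(c1OCc3ccccc3)C[C@H](OCc1ccccc1)[C@@H](c1cc(OCc3ccccc3)c(OCc3ccccc3)c(OCc3ccccc3)c1)O2 | intermediate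
14 | protected dimer, upper unit (2R,3S,4R) | Oc1ccc2c(c1)O[C@H](c1cc(OCc3ccccc3)c(OCc3ccccc3)c(OCc3ccccc3)c1)[C@@H](O)[C@H]2c1c(OCc3ccccc3)c(Br)c2c(c1OCc3ccccc3)C[C@H](OCc1ccccc1)[C@@H](c1cc(OCc3ccccc3)c(OCc3ccccc3)c(OCc3ccccc3)c1)O2 | intermediate
15 | robinetinidol-(4β→6)-gallocatechin | Oc1ccc2c(c1)O[C@H](c1cc(O)c(O)c(O)c1)[C@@H](O)[C@H]2c1c(O)cc2c(c1O)C[C@H](O)[C@@H](c1cc(O)c(O)c(O)c1)O2 | target

**Step count and risks**
Total steps: 10. Longest linear sequence: 8 (steps 1–4 and 7–10).

Three steps most likely to fail: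

Step 3 (proposed method). The Henry addition is reversible, so the C2 configuration may erode before the hydroxyl is locked into ring C; the nitronate may add to the dienone of a second molecule; and residual alcohol solvent may capture the dienone in place of the tethered hydroxyl. The fallback uses known chemistry and sets out from 4. Condensation with nitromethane (NH4OAc, AcOH, heat) would give (E)-1,2,3-tris(benzyloxy)-5-(2-nitroethenyl)benzene F1. An amine-catalysed enantioselective oxa-Michael–Henry–dehydration cascade of this nitroalkene with 2,4-dihydroxybenzaldehyde (chiral diarylprolinol silyl ether, carboxylic acid co-catalyst, antipode chosen for 2R) would then give 8, where the route is rejoined; ring C is then closed through O1–C2 and C3–C4 and steps 3 and 4 are bypassed.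

Step 7. The hindered, bromine-bearing arene may add too slowly to the donor-substituted nitroalkene, and the facial bias at C4 may be weak. The fallback sets out from 7 and makes the C4–C6 bond through a benzylic cation of the 2,3-cis series. A Nef reaction (KOt-Bu, −78 °C; aq. TiCl3/NH4OAc) would give (2R)-7-hydroxy-2-[3,4,5-tris(benzyloxy)phenyl]chroman-3-one F2. LiBH(s-Bu)3 at −78 °C, attacking anti to the C2 aryl, would give (2R,3R)-2-[3,4,5-tris(benzyloxy)phenyl]chroman-3,7-diol F3. DDQ in CH2Cl2–MeOH would give (2R,3R,4S)-4-methoxy-2-[3,4,5-tris(benzyloxy)phenyl]chroman-3,7-diol F4. BF3·OEt2 at −78 °C would ionize it, and 11 should attack C4 trans to both the C3 hydroxyl and the C2 aryl, giving the (2R,3R,4R) C3 epimer of 14 F5. Swern oxidation of its single free secondary alcohol would give 13, where the route is rejoined.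

Step 8. The nitronate may expel the O1 aryloxide (E1cB ring opening and reclosure, which scrambles C2), and the new ketone may enolize toward C2 or C4. The fallback sets out from 12. SnCl2·2H2O/PhSH/Et3N in MeCN would reduce the secondary nitro group to the upper-unit (2R,4R) chroman-3-one oxime F6 without a nitronate being held in solution. Exchange with glyoxylic acid (aq. AcOH, NaOAc, rt) would release ketone 13, where the route is rejoined.

**Further compounds**
F1 | step 3 | (E)-1,2,3-tris(benzyloxy)-5-(2-nitroethenyl)benzene | [O-][N+](=O)/C=C/c1cc(OCc2ccccc2)c(OCc2ccccc2)c(OCc2ccccc2)c1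
F2 | step 7 | (2R)-7-hydroxy-2-[3,4,5-tris(benzyloxy)phenyl]chroman-3-one | Oc1ccc2c(c1)O[C@H](c1cc(OCc3ccccc3)c(OCc3ccccc3)c(OCc3ccccc3)c1)C(=O)C2
F3 | step 7 | (2R,3R)-2-[3,4,5-tris(benzyloxy)phenyl]chroman-3,7-diol | Oc1ccc2c(c1)O[C@H](c1cc(OCc3ccccc3)c(OCc3ccccc3)c(OCc3ccccc3)c1)[C@H](O)C2
F4 | step 7 | (2R,3R,4S)-4-methoxy-2-[3,4,5-tris(benzyloxy)phenyl]chroman-3,7-diol | Oc1ccc2c(c1)O[C@H](c1cc(OCc3ccccc3)c(OCc3ccccc3)c(OCc3ccccc3)c1)[C@H](O)[C@H]2OC
F5 | step 7 | C3 epimer of 14, upper unit (2R,3R,4R) | Oc1ccc2c(c1)O[C@H](c1cc(OCc3ccccc3)c(OCc3ccccc3)c(OCc3ccccc3)c1)[C@H](O)[C@H]2c1c(OCc3ccccc3)c(Br)c2c(c1OCc3ccccc3)C[C@H](OCc1ccccc1)[C@@H](c1cc(OCc3ccccc3)c(OCc3ccccc3)c(OCc3ccccc3)c1)O2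
F6 | step 8 | oxime of 13, upper unit (2R,4R), E/Z mixture | Oc1ccc2c(c1)O[C@H](c1cc(OCc3ccccc3)c(OCc3ccccc3)c(OCc3ccccc3)c1)C(=NO)[C@H]2c1c(OCc3ccccc3)c(Br)c2c(c1OCc3ccccc3)C[C@H](OCc1ccccc1)[C@@H](c1cc(OCc3ccccc3)c(OCc3ccccc3)c(OCc3ccccc3)c1)O2
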